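Target is what the flask is for, but the question concerns the electrophile behind it, so follow that.

| flask | electrophile | nucleophile | free base | scavenger | remark | time |
|---|---|---|---|---|---|---|
| west | 0.42 M | 0.84 M | 0.44 M | 0.63 M | run made earlier |  |
| north-west | 0.42 M | 0.84 M | 0.99 M | 0.63 M | run made earlier |  |
| eta | 0.42 M | 0.840 M | 0.340 M | 0.630 M |  | 3.0 h |
| alpha | 0.42 M | 0.840 M | 0.670 M | 0.630 M |  | 3.0 h |

| run | time / min | electrophile / % | target / % |
|---|---|---|---|
| west | 8.00 | 96.0 | 4.3 |
| west | 15.0 | 91.5 | 7.0 |
| west | 25.0 | 86.8 | 12.1 |
| west | 50.0 | 76.7 | 19.8 |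
| west | 90.0 | 64.0 | 29.5 |
| north-west | 20.0 | 90.7 | 8.9 |
| north-west | 40.0 | 81.6 | 15.1 |
| north-west | 50.0 | 77.3 | 17.2 |
| north-west | 80.0 | 66.0 | 21.6 |
| north-west | 90.0 | 63.7 | 21.3 |

(each reading ± 0.5 percentage points)

1. part of the electrophile that has reacted at the end, eta
2. part of the electrophile that has reacted at the end, alpha
3. what raising the concentration of free base from its lowest to its highest value here does to the part of the electrophile that has reacted (changes below 5 percentage points count as none) (no change / it rises / it falls)



Compare the last readings: at 90.0 min the west run keeps 64.0 % of its electrophile and the north-west run 63.7 %, though free base rises from 0.44 M to 0.99 M. So leave free base out of the electrophile's loss. Assume each electrophile takes one nucleophile: divide the two rates, time drops out, and [nucleophile] falls by what [electrophile] loses. From the west run, read the rate of electrophile loss divided by [electrophile][nucleophile], the pairing constant or second-order rate constant: 0.393 M⁻¹ h⁻¹. Integrate it to 3.0 h: eta and alpha, alike in electrophile and nucleophile, each lose 56.2 % by my reckoning.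

The forecast gives 56 % for eta, 56 % for alpha and no change, reasoning that “its loss is zero order in base”.

The simulation gives 56.7 % for eta and 56.7 % for alpha; raising free base from its lowest to its highest value here brings no change, a change of 0 percentage points.

    electrophile + nucleophile → acid set free + target (k = 0.400 M⁻¹ h⁻¹)
    nucleophile + acid set free ⇌ protonated nucleophile, settled at all times (K = 12.0 M⁻¹)
    acid set free + free base ⇌ salt of the base, settled at all times (K = 22000 M⁻¹)
    electrophile + acid set free ⇌ idle adduct, settled at all times (K = 3.90 M⁻¹)
    acid set free + scavenger → scavenged by-product (k = 5.30 M⁻¹ h⁻¹)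
    acid set free + target → side product (k = 12.0 M⁻¹ h⁻¹)
    free base + target → over-reaction product (k = 0.820 M⁻¹ h⁻¹)

Eta and alpha match in conversion but not in content: at 3.0 h target stands at 46.5 % in eta and 31.8 % in alpha, with over-reaction product at 10.1 % and 24.9 %. Now put 0.393 M⁻¹ h⁻¹ to a flask like eta but charged with 0.17 M of electrophile: it reckons 60.2 % reacted at 3.0 h, and that simulated flask shows 60.7 %.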